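(The readings were generated by integration for substances that don't exist; scatter was added.)

You cannot have the whole charge of L standing as Z: in the birch run E climbs from 1.1% to 25.2% of the L charged, and it climbs beside Z.

| flask | L | X | remark | time |
|---|---|---|---|---|
| birch | 9.5 mM | 28.5 mM | run made earlier |  |
| oak | 38 mM | 28.5 mM | run made earlier |  |
| spring | 19 mM | 28.5 mM |  | 8.0 d |
| autumn | 19 mM | 28.5 mM |  | 10 d |
| dusk | 19 mM | 28.5 mM |  | 15 d |

| run | time / d | L / % | Z / % | E / % |
|---|---|---|---|---|
| birch | 0.417 | 84.5 | 13.6 | 1.1 |
| birch | 0.625 | 78.3 | 20.0 | 2.2 |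
| birch | 0.833 | 72.0 | 24.4 | 3.6 |
| birch | 1.25 | 60.9 | 32.2 | 6.6 |
| birch | 2.08 | 45.1 | 42.9 | 12.2 |
| birch | 3.00 | 32.3 | 49.5 | 18.4 |
| birch | 5.00 | 16.2 | 58.6 | 25.2 |
| oak | 0.625 | 79.3 | 18.9 | 2.4 |
| oak | 1.25 | 65.2 | 28.8 | 6.0 |
| oak | 2.08 | 52.6 | 36.8 | 11.2 |
| oak | 3.00 | 42.3 | 41.7 | 15.3 |
| oak | 4.00 | 35.7 | 44.6 | 19.2 |
| oak | 5.00 | 31.2 | 48.2 | 21.5 |

(scatter of a reading: 0.3 percentage points)

* which of these there is most of at the end, counted by the L in it, spring (Z / E / L)
* which of these there is most of at the end, counted by the L in it, autumn (Z / E / L)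
* which of these there is most of at the end, counted by the L in it, dusk (Z / E / L)
* final amount of the leader among these, as a percentage of the L charged, in spring
* final amount of the leader among these, as a percentage of the L charged, in autumn
* final amount of the leader among these, as a percentage of the L charged, in dusk

- reactions considered so far: L + X -> Z; X -> G; Z <-> E

The charges look sound, so your decision is how long to leave the flask. For that you need a ceiling on Z. Call it the Z share: the part of the reacted L that stands as Z once Z and E balance. It is one over one plus the balance ratio, E over Z.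

E rises at a forward constant times the gap between Z and E divided by that ratio. My first guess for the ratio is the last birch reading, 0.430. Put it into E's rise from 0.833 d to 1.25 d, and the forward constant is 0.438 d⁻¹. Put that into the rise from 3.00 d to 5.00 d, and the ratio becomes 0.471. Go round once more: the constant is 0.412 d⁻¹ and the ratio 0.476. The share is then 67.7%, a reading from the birch run.

The new recipe gives 1.50 equivalents of X, so L is the limiting reagent, and the ceiling on Z is the share of the L charged. With the share above one half, Z outweighs E at balance.

The forecast names Z, Z and Z as leaders, at 62%, 64% and 66.5%: “Z is therefore about 68% of converted L and stays the leader”. On those numbers dusk stands closest to the ceiling, so I would run dusk.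

    L + X → Z, rate k1*[L]*[X]^0.5 (k = 0.100 M⁻⁰·⁵ h⁻¹)
    X → G (k = 1.00 × 10⁻⁵ h⁻¹)
    Z ⇌ E (K = 0.490, k = 0.0160 h⁻¹)

Z leads in each flask, at 61.9%, 63.9% and 66.2%. Dusk has not quite come to rest. At 150 d Z reads 67.1% and E 32.9%, with L at 0%, so dusk would still gain 0.90 percentage points, and spring 5.2 points. Now take a neighbour of autumn, held to the same time and the same X. With 76 mM of L, X is the limiting one, so the ceiling is the share times X over L, 25.4%. That flask ends with X at 0%, Z at 25.2% and L leading at 63%.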